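(Readings and results are simulated from invented constants, noise included.)

You asked how much target the flask holds at 5.0 min, and your hunch was that the percent carries over unchanged from the red run.

| flask | substrate | gas phase | remark | time |
|---|---|---|---|---|
| ochre | 0.095 M | 46 mM (held) | run made earlier |  |
| red | 0.14 M | 46 mM (held) | run made earlier |  |
| flask | 0.19 M | 46 mM (held) |  | 5.0 min |

- ochre (time / min: target / %): 0.333: 0.9; 1.00: 1.6; 1.50: 3.5; 2.50: 7.9; 4.00: 13.9; 5.00: 15.6; 6.00: 19.7
- red (time / min: target / %): 0.833: 1.0; 1.50: 3.2; 2.50: 7.5; 3.00: 7.8; 4.00: 10.6; 5.00: 12.4; 6.00: 14.3

(readings scatter by 0.5 percentage points)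

- at the start none of the gas phase is in solution

- target at 5.0 min, in percent of the substrate charged
- the change that raises the amount of target at 5.0 min, in percent of the substrate charged most ("none" if none brings more than 2 percentage points) (south-east / north / none)
- amount of target at 5.0 min, in percent of the substrate charged, after south-east

- south-east: doubling the transfer coefficient of the gas phase, all else as stated
- north: doubling the saturation concentration of gas phase, all else as stated

- Your hunch means c(target) grows in step with c(substrate), an exponent of 1. You can test that on the readings.
- Sum c(target) over the readings from 4.00 min to 6.00 min in each run. Both runs share those clock times, so time drops out of the red-to-ochre ratio.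
- That ratio is 1.12, for 1.47 times the substrate.
- Call n the charge exponent: the logarithm of the target ratio divided by the logarithm of the charge ratio. It is an apparent order in substrate, and it carries the scatter of the readings.
- Here n = 0.286, so your hunch fails.
- If n holds up to this flask, then at equal time and gas the percent scales with the charge to the power n minus 1. From the red reading of 12.4 % at 5.00 min, I reckon 9.97 % for this flask.
- Both runs held the gas at 46 mM, so n says nothing about south-east or north.
- The forecast gives 10 % (8.8 % to 11.5 %), north as best and 11 % after south-east; its ground: “The order in substrate is therefore low”.
- The flask gives 10.0 %. North adds 9.4 percentage points, and south-east reaches 14.9 %.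

    substrate + dissolved gas → target (k = 2.87 L mol⁻¹ min⁻¹)
    substrate + target → side product (k = 1.82 L mol⁻¹ min⁻¹)
    gas phase ⇌ dissolved gas, rate k3*(csat - [dissolved gas]) (kL = 0.406 min⁻¹)
    dissolved gas ⇌ dormant form (K = 1.50, k = 0.0973 min⁻¹)
    dissolved gas → decomposed reagent (k = 0.0992 min⁻¹)

- From red to this flask, the exponent reads 0.304. Now carry n down from this flask to the neighbour with 0.048 M of substrate, time held. You get 26.8 %, but the neighbour gives 20.3 %. Between these two flasks the exponent reads 0.489, higher than n. At 5.00 min, side product stands at 15.3 % in this flask and at 6.55 % in the neighbour.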